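(All runs stem from a simulated flask from invented constants, noise included.)

The process chemist opened the meeting with the earlier runs and the questions on the table.

| flask | substrate | partner | temperature | remark | time |
|---|---|---|---|---|---|
| theta | 0.40 M | 1 equiv | 105 °C | run made earlier |  |
| eta | 0.56 M | 1 equiv | 116 °C | run made earlier |  |
| delta | 0.88 M | 1 equiv | 105 °C | run made earlier |  |
| gamma | 0.40 M | 1.5 equiv | 116 °C | run made earlier |  |
| north | 0.40 M | 1.00 equiv |  | everything together at the start at 70 °C, warmed to 110 °C at 3.0 h | 8.0 h |
| north-west | 0.40 M | 1.00 equiv | 110 °C | everything together at the start | 8.0 h |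
| south-west | 0.40 M (fed, over 50 min) | 1.00 equiv | 110 °C | all else is in the flask from the start; the feed brings no volume worth counting | 8.0 h |
| east | 0.40 M | 1.00 equiv (fed, over 3.0 h) |  | the addition at 70 °C, then warmed to 110 °C; the feed brings no volume worth counting | 8.0 h |
| south-east | 0.40 M (fed, over 3.0 h) | 1.00 equiv | 110 °C | all else is in the flask from the start; the feed brings no volume worth counting | 8.0 h |

| run | time / h | self-condensation product / % | target / % | substrate / % |
|---|---|---|---|---|
| theta | 1.33 | 44.9 | 29.8 | 23.0 |
| theta | 2.50 | 53.5 | 38.4 | 11.4 |
| theta | 4.00 | 51.7 | 40.7 | 5.4 |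
| theta | 5.00 | 51.2 | 43.7 | 3.6 |
| theta | 6.00 | 53.8 | 44.2 | 1.9 |
| theta | 8.00 | 53.0 | 46.6 | 2.6 |
| eta | 0.333 | 46.5 | 19.2 | 30.2 |
| eta | 1.00 | 56.7 | 31.3 | 9.1 |
| eta | 1.50 | 59.2 | 36.0 | 4.6 |
| eta | 2.50 | 59.4 | 37.1 | 2.1 |
| eta | 4.00 | 59.1 | 39.1 | 0 |
| eta | 5.00 | 59.6 | 39.8 | 1.2 |
| delta | 0.417 | 43.5 | 17.3 | 37.2 |
| delta | 0.667 | 52.4 | 23.6 | 26.3 |
| delta | 1.00 | 55.9 | 26.1 | 17.7 |
| delta | 2.00 | 61.3 | 33.2 | 5.5 |
| delta | 3.00 | 60.5 | 37.8 | 3.3 |
| delta | 5.00 | 60.2 | 37.4 | 2.4 |
| gamma | 0.417 | 43.9 | 25.0 | 31.9 |
| gamma | 1.33 | 50.7 | 40.5 | 6.0 |
| gamma | 2.00 | 54.1 | 45.1 | 4.3 |
| gamma | 3.00 | 52.2 | 44.8 | 2.0 |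
| gamma | 5.00 | 51.2 | 48.2 | 0 |

(standard deviation of a reading: 1 percentage point)

- percent here means substrate units held: one self-condensation product counts as two
- the numbers in the tables scatter with a standard deviation of 1 percentage point

* which flask leads in amount of self-condensation product, in percent of the substrate charged ("all alike" within 1.5 percentage points) (north / north-west / south-west / east / south-east / all alike)
* how much self-condensation product is there at the end, in percent of the substrate charged: north
* how much self-condensation product is there at the end, in percent of the substrate charged: north-west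
* how much self-condensation product is there at the end, in percent of the substrate charged: south-west
* how much self-condensation product is there at the end, in percent of the substrate charged: east
* how much self-condensation product is there at the end, in percent of the substrate charged: south-east

She proposed following one substrate molecule. At each moment it either meets partner and becomes target, or meets a second substrate and becomes self-condensation product, and she took the odds between these as proportional to c_substrate/c_partner. She read the constant from the theta run. At 1.33 h product stood to target as 1.51, while c_substrate/c_partner had fallen from unity to 0.328, a rough mean of 0.664. That gives 2.27. She named this g, the fork factor (a selectivity factor): the odds for product against target at equal concentrations. The theta run is somewhat colder than 110 °C, she noted.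

The kineticist asked what ratio south-east holds. The first reading of the theta run gives the substrate an overall first-order constant of 1.11 h⁻¹, so its mean life reads 0.901 h, shorter than the south-east feed. Substrate in south-east should therefore level off near 30.2% of the charge, and after the climb of one mean life it averages 21.1% over the feed. Counting half of the substrate gone by the end of the feed as target puts mean partner at 82.5% of its charge. The odds for south-east are then 0.579, below g, and the meeting wrote down 36.7% product for that flask.

The forecast named east as leader at 56%, with north-west at 55.5%, south-west at 52%, north at 51% and south-east at 50%, above the meeting's figure, holding for south-east that “partner depletion limits the gain”.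

North-west leads with 54.5%, and south-east gives 40.8%; north has 50.3%, south-west 49.4%, east 52.7%.

    substrate + partner → target, rate k1*[substrate]*[partner]^0.5 (k = 0.0176 M⁻⁰·⁵ min⁻¹, Ea = 75.0 kJ mol⁻¹)
    2 substrate → self-condensation product (k = 0.0391 M⁻¹ min⁻¹, Ea = 100 kJ mol⁻¹)
    (constants at 110 °C)

Over its first 3.0 h, south-east held on average c_substrate 0.0885 M and c_partner 0.333 M. Multiplied by g, that ratio gives odds of 0.603, and south-east ends with product to target at 0.706.

For the neighbour, south-east repeated at 125 °C, the eta run serves as stand-in, though it is richer and colder. Its first reading gives a fork factor of 3.53 and a constant of 3.60 h⁻¹, hence a level of 9.27% and odds of 0.384, lower than the meeting's odds for south-east. The neighbour gives 36.4% product against 63.5% target, odds of 0.573.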